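In disydonol C, ring A and ring B each hold, adjacent to the phenolic oxygen, a benzylic carbon bearing OH, CH3 and an identical 4-methylpentyl group; these two carbons are the only stereocentres. The plan cuts both carbinol-carbon–CH2(chain) bonds in one retrosynthetic stroke. A twofold lithiation–borylation of an (R,R)-bis(N,N-diisopropylcarbamate) with 4-methylpentyl pinacol boronate should create both bonds and both fully substituted carbons stereospecifically by 1,2-metalate rearrangement. The substrate is the complete diarylmethane with two (R)-1-arylethyl carbamates, methyl-protected phenols and a triisopropylsilyl-protected ring B CH2OH. It is assembled from a single enantioenriched monomer by Negishi coupling.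

Key step: step 10

Remark: at each centre the chain takes the place of the benzylic hydrogen and an oxygen returns to the site of the carbamate oxygen, so the R carbamate carbons become S carbinol carbons only because 4-methylpentyl outranks methyl.

Step 1
Reactants: 1 methyl 4-acetyl-3-hydroxybenzoate
Product: 2 methyl 4-acetyl-3-methoxybenzoate
Conditions: MeI, K2CO3, acetone, reflux
Reagents that add atoms: iodomethane, SMILES CI
Why: Williamson ether synthesis, in which carbonate ionises the acidic ortho-acyl phenol and the phenoxide is O-methylated by SN2 while ketone and ester stay inert.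

Step 2
Reactants: 2 methyl 4-acetyl-3-methoxybenzoate
Product: 3 methyl 4-[(1R)-1-hydroxyethyl]-3-methoxybenzoate
Conditions: RuCl(p-cymene)[(R,R)-TsDPEN] (1 mol %), HCO2H/Et3N (5:2), 30 °C
Reagents that add atoms: none
Why: Noyori–Ikariya asymmetric transfer hydrogenation, in which the ruthenium hydride of the (R,R)-TsDPEN complex delivers hydrogen to one face of the aryl methyl ketone through an outer-sphere transition state organised by an arene CH/π contact, which should set the (R)-carbinol centre and leave the ester untouched.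

Step 3
Reactants: 3 methyl 4-[(1R)-1-hydroxyethyl]-3-methoxybenzoate; 4 N,N-diisopropylcarbamoyl chloride
Product: 5 methyl 4-[(1R)-1-(N,N-diisopropylcarbamoyloxy)ethyl]-3-methoxybenzoate
Conditions: Et3N, DMAP (cat.), toluene, 100 °C
Reagents that add atoms: none
Why: Carbamoylation (acyl substitution at the carbamoyl chloride by the secondary alcohol with Et3N as acid scavenger), which breaks no bond at the stereocentre and so keeps the (R) configuration.

Step 4
Reactants: 5 methyl 4-[(1R)-1-(N,N-diisopropylcarbamoyloxy)ethyl]-3-methoxybenzoate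
Product: 6 (1R)-1-[4-(hydroxymethyl)-2-methoxyphenyl]ethyl N,N-diisopropylcarbamate
Conditions: LiBH4, THF, 0 → 50 °C
Reagents that add atoms: none
Why: Chemoselective hydride reduction, since LiBH4 reduces the methyl ester to the primary alcohol but does not attack the hindered, weakly electrophilic N,N-diisopropylcarbamate.

Step 5
Reactants: 6 (1R)-1-[4-(hydroxymethyl)-2-methoxyphenyl]ethyl N,N-diisopropylcarbamate
Product: 7 (1R)-1-[4-(bromomethyl)-2-methoxyphenyl]ethyl N,N-diisopropylcarbamate
Conditions: CBr4, PPh3, CH2Cl2, 0 °C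
Reagents that add atoms: tetrabromomethane, SMILES BrC(Br)(Br)Br
Why: Appel reaction, in which the primary benzylic alcohol is activated as an alkoxyphosphonium ion and displaced by bromide under neutral conditions that leave the carbamate and its stereocentre alone.

Step 6
Reactants: 6 (1R)-1-[4-(hydroxymethyl)-2-methoxyphenyl]ethyl N,N-diisopropylcarbamate
Product: 8 (1R)-1-[5-bromo-4-(hydroxymethyl)-2-methoxyphenyl]ethyl N,N-diisopropylcarbamate
Conditions: NBS, MeCN, 0 °C → rt, dark
Reagents that add atoms: N-bromosuccinimide, SMILES O=C1CCC(=O)N1Br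
Why: Electrophilic aromatic bromination directed by the methoxy group to its para position (ring carbon 5, next to CH2OH), the only activated site that is neither occupied nor flanked by two substituents, under polar dark conditions that avoid benzylic radical bromination.

Step 7
Reactants: 8 (1R)-1-[5-bromo-4-(hydroxymethyl)-2-methoxyphenyl]ethyl N,N-diisopropylcarbamate
Product: 9 (1R)-1-[5-bromo-2-methoxy-4-(triisopropylsilyloxymethyl)phenyl]ethyl N,N-diisopropylcarbamate
Conditions: TIPSCl, imidazole, DMF, rt
Reagents that add atoms: chlorotriisopropylsilane, SMILES CC(C)[Si](Cl)(C(C)C)C(C)C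
Why: Imidazole-promoted silylation of the primary alcohol, with the bulky triisopropylsilyl group chosen because it withstands sec-butyllithium at −78 °C and aqueous hydroxide later on.

Step 8
Reactants: 7 (1R)-1-[4-(bromomethyl)-2-methoxyphenyl]ethyl N,N-diisopropylcarbamate; 9 (1R)-1-[5-bromo-2-methoxy-4-(triisopropylsilyloxymethyl)phenyl]ethyl N,N-diisopropylcarbamate
Product: 11 (R,R)-bis(carbamate) (1R)-1-{4-[(5-{(1R)-1-[(diisopropylcarbamoyl)oxy]ethyl}-4-methoxy-2-{[(triisopropylsilyl)oxy]methyl}phenyl)methyl]-2-methoxyphenyl}ethyl N,N-diisopropylcarbamate, via benzylic zinc bromide 10 (not isolated)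
Conditions: 7 (1.3 equiv), Zn dust, LiCl, THF, 0 °C → rt; then 9, Pd(OAc)2 (2 mol %), SPhos (4 mol %), THF, rt → 50 °C
Reagents that add atoms: none
Why: Negishi cross-coupling, in which zinc inserts into the benzylic C–Br bond of 7 and zerovalent palladium ligated by SPhos undergoes oxidative addition to the hindered electron-rich aryl bromide 9, transmetalation and reductive elimination to form the aryl–CH2 bond without base, so both carbamates, the silyl ether and both remote (R) centres are unaffected.

Step 9
Reactants: 12 1-bromo-4-methylpentane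
Product: 14 4,4,5,5-tetramethyl-2-(4-methylpentyl)-1,3,2-dioxaborolane, via 4-methylpentylmagnesium bromide 13 (not isolated)
Conditions: Mg, I2 (cat.), THF, rt → 40 °C; then 2-isopropoxy-4,4,5,5-tetramethyl-1,3,2-dioxaborolane, −78 °C → rt
Reagents that add atoms: 2-isopropoxy-4,4,5,5-tetramethyl-1,3,2-dioxaborolane, SMILES CC(C)OB1OC(C)(C)C(C)(C)O1
Why: Grignard formation followed by borylation, in which the alkylmagnesium bromide adds to boron and isopropoxide is expelled, a standard route to primary alkyl pinacol boronates.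

Step 10
Reactants: 11 (R,R)-bis(carbamate); 14 4,4,5,5-tetramethyl-2-(4-methylpentyl)-1,3,2-dioxaborolane (two equivalents react)
Product: 17 (R,R)-bis(tertiary benzylic pinacol boronate) in which each former CH(CH3)O-carbamate carbon bears CH3 with 4-methylpentyl plus the dioxaborolane, via dilithiated bis(carbamate) 15 (not isolated), via dilithium bis(boronate complex) 16 (not isolated)
Conditions: s-BuLi (2.6 equiv), Et2O, −78 °C, 1 h; 14 (3.0 equiv), −78 °C, 2 h; MgBr2 in MeOH (1 M), −78 °C → rt
Reagents that add atoms: none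
Why: Each carbamate carbonyl pre-complexes sec-butyllithium and guides removal of its own benzylic hydrogen with retention to give the configurationally stable dilithiated species 15; each C–Li centre then adds to the boron of 14 with retention to give 16, and on warming each 4-methylpentyl group shifts from boron to carbon antiperiplanar to the departing carbamate, with inversion at carbon. This is the lithiation–borylation of enantioenriched secondary benzylic carbamates with alkyl pinacol boronates, a known stereospecific 1,2-metalate rearrangement, run here at two independent sites of one molecule. No ring is closed; two C–C bonds and two fully substituted carbons are formed. Each new stereocentre is governed only by the configuration of its own carbamate carbon (retentive borylation, invertive migration), so (R,R)-11 should give the bis(boronate) that oxidises to the (S,S)-diol. The step needs benzylic C–H removal next to each carbamate to be faster than deprotonation of the doubly benzylic bridging CH2, of the CH2OSi group or of the rings, which carbamate-directed lithiation at −78 °C in Et2O should secure. It also needs migration to outrun reversal of boronate formation at the electron-rich ortho-methoxyaryl centres, which MgBr2 in MeOH promotes.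

Step 11
Reactants: 17 (R,R)-bis(tertiary benzylic pinacol boronate)
Product: 18 (2S)-2-{4-[(5-[(2S)-2-hydroxy-6-methylheptan-2-yl]-4-methoxy-2-{[(triisopropylsilyl)oxy]methyl}phenyl)methyl]-2-methoxyphenyl}-6-methylheptan-2-ol
Conditions: NaOH (2 M aq.), H2O2 (30 % aq.), THF, 0 °C → rt
Reagents that add atoms: hydrogen peroxide, SMILES OO
Why: Boronate oxidation, in which hydroperoxide adds to each boron and the tertiary carbon migrates from boron to oxygen with retention, so both C–B carbons become the (S)-carbinols while the methyl ethers and the silyl ether are untouched.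

Step 12
Reactants: 18 bis(tertiary alcohol) silyl ether
Product: 19 (2S)-2-{4-[(2-(hydroxymethyl)-5-[(2S)-2-hydroxy-6-methylheptan-2-yl]-4-methoxyphenyl)methyl]-2-methoxyphenyl}-6-methylheptan-2-ol
Conditions: Bu4NF, THF, 0 °C → rt
Reagents that add atoms: none
Why: Fluoride-mediated desilylation driven by the strong Si–F bond, placed after the oxidation because fluoride would protodeboronate tertiary benzylic boronates, and mild enough for the tertiary alcohols.

Step 13
Reactants: 19 triol bis(methyl ether)
Product: 20 disydonol C, 2-[(2S)-2-hydroxy-6-methylheptan-2-yl]-5-({4-hydroxy-5-[(2S)-2-hydroxy-6-methylheptan-2-yl]-2-(hydroxymethyl)phenyl}methyl)phenol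
Conditions: NaSEt (excess), DMF, 120 °C
Reagents that add atoms: none
Why: Nucleophilic demethylation (SN2 attack of ethanethiolate at each O-methyl carbon with phenoxide as leaving group) in a medium that is never acidic, so the ionisable tertiary benzylic alcohols should survive and no bond at either stereocentre is touched.

Compound list
1 | methyl 4-acetyl-3-hydroxybenzoate | COC(=O)c1ccc(C(C)=O)c(O)c1 | starting material
2 | methyl 4-acetyl-3-methoxybenzoate | COC(=O)c1ccc(C(C)=O)c(OC)c1 | intermediate
3 | methyl 4-[(1R)-1-hydroxyethyl]-3-methoxybenzoate | COC(=O)c1ccc([C@@H](C)O)c(OC)c1 | intermediate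
4 | N,N-diisopropylcarbamoyl chloride | CC(C)N(C(C)C)C(Cl)=O | starting material
5 | methyl 4-[(1R)-1-(N,N-diisopropylcarbamoyloxy)ethyl]-3-methoxybenzoate | COC(=O)c1ccc([C@@H](C)OC(=O)N(C(C)C)C(C)C)c(OC)c1 | intermediate
6 | (1R)-1-[4-(hydroxymethyl)-2-methoxyphenyl]ethyl N,N-diisopropylcarbamate | C[C@@H](OC(=O)N(C(C)C)C(C)C)c1ccc(CO)cc1OC | intermediate
7 | (1R)-1-[4-(bromomethyl)-2-methoxyphenyl]ethyl N,N-diisopropylcarbamate | C[C@@H](OC(=O)N(C(C)C)C(C)C)c1ccc(CBr)cc1OC | intermediate
8 | (1R)-1-[5-bromo-4-(hydroxymethyl)-2-methoxyphenyl]ethyl N,N-diisopropylcarbamate | C[C@@H](OC(=O)N(C(C)C)C(C)C)c1cc(Br)c(CO)cc1OC | intermediate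
9 | (1R)-1-[5-bromo-2-methoxy-4-(triisopropylsilyloxymethyl)phenyl]ethyl N,N-diisopropylcarbamate | C[C@@H](OC(=O)N(C(C)C)C(C)C)c1cc(Br)c(CO[Si](C(C)C)(C(C)C)C(C)C)cc1OC | intermediate
10 | {4-[(1R)-1-(N,N-diisopropylcarbamoyloxy)ethyl]-3-methoxybenzyl}zinc bromide (not isolated) | C[C@@H](OC(=O)N(C(C)C)C(C)C)c1ccc(C[Zn]Br)cc1OC | intermediate
11 | (R,R)-bis(carbamate): (1R)-1-{4-[(5-{(1R)-1-[(diisopropylcarbamoyl)oxy]ethyl}-4-methoxy-2-{[(triisopropylsilyl)oxy]methyl}phenyl)methyl]-2-methoxyphenyl}ethyl N,N-diisopropylcarbamate | C[C@@H](OC(=O)N(C(C)C)C(C)C)c1ccc(Cc2cc([C@@H](C)OC(=O)N(C(C)C)C(C)C)c(OC)cc2CO[Si](C(C)C)(C(C)C)C(C)C)cc1OC | intermediate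
12 | 1-bromo-4-methylpentane | CC(C)CCCBr | starting material
13 | 4-methylpentylmagnesium bromide (not isolated) | CC(C)CCC[Mg]Br | intermediate
14 | 4,4,5,5-tetramethyl-2-(4-methylpentyl)-1,3,2-dioxaborolane | CC(C)CCCB1OC(C)(C)C(C)(C)O1 | intermediate
15 | dilithiated bis(carbamate): 11 with lithium in place of each benzylic hydrogen, configuration retained (not isolated) | C[C@@]([Li])(OC(=O)N(C(C)C)C(C)C)c1ccc(Cc2cc([C@@]([Li])(C)OC(=O)N(C(C)C)C(C)C)c(OC)cc2CO[Si](C(C)C)(C(C)C)C(C)C)cc1OC | intermediate
16 | dilithium bis(boronate complex): each carbamate carbon bonded to a tetracoordinate boron that carries the pinacol unit and a 4-methylpentyl group (not isolated) | C[C@@]([B-]1(CCCC(C)C)OC(C)(C)C(C)(C)O1)(OC(=O)N(C(C)C)C(C)C)c1ccc(Cc2cc([C@@]([B-]3(CCCC(C)C)OC(C)(C)C(C)(C)O3)(C)OC(=O)N(C(C)C)C(C)C)c(OC)cc2CO[Si](C(C)C)(C(C)C)C(C)C)cc1OC.[Li+].[Li+] | intermediate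
17 | (R,R)-bis(tertiary benzylic pinacol boronate): 2-[(2R)-2-{2-methoxy-4-[(4-methoxy-5-[(2R)-6-methyl-2-(4,4,5,5-tetramethyl-1,3,2-dioxaborolan-2-yl)heptan-2-yl]-2-{[(triisopropylsilyl)oxy]methyl}phenyl)methyl]phenyl}-6-methylheptan-2-yl]-4,4,5,5-tetramethyl-1,3,2-dioxaborolane | CC(C)CCC[C@](C)(B1OC(C)(C)C(C)(C)O1)c1ccc(Cc2cc([C@@](C)(B3OC(C)(C)C(C)(C)O3)CCCC(C)C)c(OC)cc2CO[Si](C(C)C)(C(C)C)C(C)C)cc1OC | intermediate
18 | (2S)-2-{4-[(5-[(2S)-2-hydroxy-6-methylheptan-2-yl]-4-methoxy-2-{[(triisopropylsilyl)oxy]methyl}phenyl)methyl]-2-methoxyphenyl}-6-methylheptan-2-ol | CC(C)CCC[C@](C)(O)c1ccc(Cc2cc([C@@](C)(O)CCCC(C)C)c(OC)cc2CO[Si](C(C)C)(C(C)C)C(C)C)cc1OC | intermediate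
19 | (2S)-2-{4-[(2-(hydroxymethyl)-5-[(2S)-2-hydroxy-6-methylheptan-2-yl]-4-methoxyphenyl)methyl]-2-methoxyphenyl}-6-methylheptan-2-ol | CC(C)CCC[C@](C)(O)c1ccc(Cc2cc([C@@](C)(O)CCCC(C)C)c(OC)cc2CO)cc1OC | intermediate
20 | disydonol C | CC(C)CCC[C@](C)(O)c1ccc(Cc2cc([C@@](C)(O)CCCC(C)C)c(O)cc2CO)cc1O | target

Total step count: 13.
Longest linear sequence: 11 steps (steps 1, 2, 3, 4, 6, 7, 8, 10, 11, 12, 13).

Steps most likely to fail, riskiest first

Step 10. Three processes may spoil it. sec-Butyllithium may deprotonate the doubly benzylic bridging CH2 instead of the second carbamate site. Only one of the two carbamates may be lithiated and borylated. Boronate formation at the ortho-methoxyaryl centres may reverse before migration and erode the stereochemical fidelity. The fallback moves the metalate rearrangement ahead of the ring union, so that no diarylmethane CH2 is present and one centre is set per molecule. It sets out from 6.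
- Silylation (TIPSCl, imidazole, DMF) gives (1R)-1-[2-methoxy-4-(triisopropylsilyloxymethyl)phenyl]ethyl N,N-diisopropylcarbamate F1.
- A single lithiation–borylation of F1 with 14 (s-BuLi, Et2O, −78 °C; then MgBr2 in MeOH) gives 2-[(2R)-2-[2-methoxy-4-(triisopropylsilyloxymethyl)phenyl]-6-methylheptan-2-yl]-4,4,5,5-tetramethyl-1,3,2-dioxaborolane F2.
- Oxidation (NaOH, H2O2) converts F2 into (2S)-2-[2-methoxy-4-(triisopropylsilyloxymethyl)phenyl]-6-methylheptan-2-ol F3.
- One portion of F3 is brominated para to the methoxy group (NBS, MeCN, 0 °C) to give (2S)-2-[5-bromo-2-methoxy-4-(triisopropylsilyloxymethyl)phenyl]-6-methylheptan-2-ol F4.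
- A second portion of F3 is desilylated (Bu4NF, THF) to (2S)-2-[4-(hydroxymethyl)-2-methoxyphenyl]-6-methylheptan-2-ol F5.
- The primary benzylic hydroxyl of F5 is converted selectively (PPh3, CBr4, CH2Cl2, −20 °C) into (2S)-2-[4-(bromomethyl)-2-methoxyphenyl]-6-methylheptan-2-ol F6.
- Miyaura borylation of F4 (B2pin2, PdCl2(dppf), KOAc, dioxane, 85 °C) gives (2S)-2-[2-methoxy-5-(4,4,5,5-tetramethyl-1,3,2-dioxaborolan-2-yl)-4-(triisopropylsilyloxymethyl)phenyl]-6-methylheptan-2-ol F7.
- Suzuki–Miyaura coupling of F7 with F6 (aqueous K3PO4 added to the same pot, 60 °C) joins the rings and comes back to the route at 18.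

Step 8. Wurtz-type homocoupling during zinc insertion may consume the benzylic bromide, or oxidative addition into the hindered, electron-rich aryl bromide may be too slow, leaving the union incomplete. The fallback reverses the polarity of the union, so that no benzylic organometallic is generated. It sets out from 9. Miyaura borylation (B2pin2, PdCl2(dppf), KOAc, dioxane, 85 °C) gives (1R)-1-[2-methoxy-5-(4,4,5,5-tetramethyl-1,3,2-dioxaborolan-2-yl)-4-(triisopropylsilyloxymethyl)phenyl]ethyl N,N-diisopropylcarbamate F8. Suzuki–Miyaura coupling of F8 with benzylic bromide 7 (PdCl2(dppf), aqueous K3PO4, THF, 60 °C) comes back to the route at 11.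

Step 2. Facial selectivity in the hydride transfer to the ortho-methoxy aryl ketone may be insufficient. Any (S)-alcohol carried forward would end up in epimers of 11 that differ only at a remote centre and would be hard to remove. The fallback replaces asymmetric catalysis by kinetic resolution. It sets out from 2.
- Reduction with NaBH4 (MeOH, 0 °C) gives racemic methyl 4-(1-hydroxyethyl)-3-methoxybenzoate F9.
- Lipase-catalysed acylation (Candida antarctica lipase B, vinyl acetate, MTBE, 35 °C), with the usual (R)-selectivity of this enzyme for 1-arylethanols, converts the (R)-enantiomer into methyl 4-[(1R)-1-acetoxyethyl]-3-methoxybenzoate F10.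
- The unreacted methyl 4-[(1S)-1-hydroxyethyl]-3-methoxybenzoate F11 is separated by chromatography.
- Methanolysis of F10 (K2CO3, MeOH, rt) comes back to the route at 3.

Further compounds
F1 | step 10 | (1R)-1-[2-methoxy-4-(triisopropylsilyloxymethyl)phenyl]ethyl N,N-diisopropylcarbamate | C[C@@H](OC(=O)N(C(C)C)C(C)C)c1ccc(CO[Si](C(C)C)(C(C)C)C(C)C)cc1OC
F2 | step 10 | 2-[(2R)-2-[2-methoxy-4-(triisopropylsilyloxymethyl)phenyl]-6-methylheptan-2-yl]-4,4,5,5-tetramethyl-1,3,2-dioxaborolane | CC(C)CCC[C@](C)(B1OC(C)(C)C(C)(C)O1)c1ccc(CO[Si](C(C)C)(C(C)C)C(C)C)cc1OC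
F3 | step 10 | (2S)-2-[2-methoxy-4-(triisopropylsilyloxymethyl)phenyl]-6-methylheptan-2-ol | CC(C)CCC[C@](C)(O)c1ccc(CO[Si](C(C)C)(C(C)C)C(C)C)cc1OC
F4 | step 10 | (2S)-2-[5-bromo-2-methoxy-4-(triisopropylsilyloxymethyl)phenyl]-6-methylheptan-2-ol | CC(C)CCC[C@](C)(O)c1cc(Br)c(CO[Si](C(C)C)(C(C)C)C(C)C)cc1OC
F5 | step 10 | (2S)-2-[4-(hydroxymethyl)-2-methoxyphenyl]-6-methylheptan-2-ol | CC(C)CCC[C@](C)(O)c1ccc(CO)cc1OC
F6 | step 10 | (2S)-2-[4-(bromomethyl)-2-methoxyphenyl]-6-methylheptan-2-ol | CC(C)CCC[C@](C)(O)c1ccc(CBr)cc1OC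
F7 | step 10 | (2S)-2-[2-methoxy-5-(4,4,5,5-tetramethyl-1,3,2-dioxaborolan-2-yl)-4-(triisopropylsilyloxymethyl)phenyl]-6-methylheptan-2-ol | CC(C)CCC[C@](C)(O)c1cc(B2OC(C)(C)C(C)(C)O2)c(CO[Si](C(C)C)(C(C)C)C(C)C)cc1OC
F8 | step 8 | (1R)-1-[2-methoxy-5-(4,4,5,5-tetramethyl-1,3,2-dioxaborolan-2-yl)-4-(triisopropylsilyloxymethyl)phenyl]ethyl N,N-diisopropylcarbamate | C[C@@H](OC(=O)N(C(C)C)C(C)C)c1cc(B2OC(C)(C)C(C)(C)O2)c(CO[Si](C(C)C)(C(C)C)C(C)C)cc1OC
F9 | step 2 | racemic methyl 4-(1-hydroxyethyl)-3-methoxybenzoate | COC(=O)c1ccc(C(C)O)c(OC)c1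
F10 | step 2 | methyl 4-[(1R)-1-acetoxyethyl]-3-methoxybenzoate | COC(=O)c1ccc([C@@H](C)OC(C)=O)c(OC)c1
F11 | step 2 | methyl 4-[(1S)-1-hydroxyethyl]-3-methoxybenzoate | COC(=O)c1ccc([C@H](C)O)c(OC)c1
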